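**Assumption:** the target has no stereocentre (it is achiral), so "single enantiomer" is read as the single (E,E) geometric isomer drawn. 4‑Ethynylphenol and the Ohira–Bestmann reagent are taken as purchasable.

## Retrosynthetic overview

1. Both aryl ketones are 2‑hydroxyaryl (salicyl) ketones, so each enone is cut at C(acyl)–Cα by retro‑hydroacylation (salicylaldehyde C–H + terminal arylacetylene, syn addition gives E), not by Claisen–Schmidt aldol.
2. Target ⇒ alkyne 8 + 2,4‑dihydroxybenzaldehyde; 8 ⇒ aldehyde 6 by one‑carbon homologation; 6 ⇒ dialdehyde 4 + 4‑ethynylphenol, where only the chelating (ortho‑OH) aldehyde reacts.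
3. Diaryl ether: 4 ⇒ SNAr of 2,5‑dihydroxy‑4‑methoxybenzaldehyde on 4‑fluorobenzaldehyde; the hydroquinone comes from para‑hydroxylation (Elbs) of 2‑hydroxy‑4‑methoxybenzaldehyde.
4. No ring is constructed: the four benzene rings are bought and joined in the order central ring → aryloxy ring (ether) → 4‑hydroxyphenyl ring (enone 1) → resorcinol ring (enone 2). No protecting groups are used.

## Route

**Step 1**
Reactants: 1, 2‑hydroxy‑4‑methoxybenzaldehyde
Product: 2, 2,5‑dihydroxy‑4‑methoxybenzaldehyde
Conditions: K2S2O8 (1.1 equiv), 10% aq NaOH, 0 °C → rt, 24 h; then aq HCl, 90 °C, 1 h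
Reagents that add atoms: potassium peroxodisulfate, [K+].[K+].[O-]S(=O)(=O)OOS(=O)(=O)[O-] (supplies the new ring oxygen)
Why: Elbs persulfate oxidation: the phenoxide attacks the peroxide O–O bond through the carbon para to O⁻ (C5, also ortho to OMe) to give an aryl sulfate that acid hydrolyses to the hydroquinone; the aldehyde tolerates these conditions (salicylaldehyde gives gentisaldehyde the same way), and a moderate yield with recovered 1 is expected.

**Step 2**
Reactants: 2, 2,5‑dihydroxy‑4‑methoxybenzaldehyde; 3, 4‑fluorobenzaldehyde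
Product: 4, 5‑(4‑formylphenoxy)‑2‑hydroxy‑4‑methoxybenzaldehyde
Conditions: 3 (1.05 equiv), K2CO3 (2.5 equiv), degassed DMF, 100 °C, N2
Reagents that add atoms: none (the 4‑formylphenyl unit comes from reactant 3; fluoride is lost)
Why: SNAr (addition–elimination) on fluoride activated by the para‑CHO; of the two phenoxides only O5 is a good nucleophile, because O2 is chelated and conjugated to the ortho‑formyl group (a vinylogous carboxylate), as in the selective 5‑O‑alkylation of 2,5‑dihydroxyaryl carbonyls.

**Step 3**
Reactants: 4, 5‑(4‑formylphenoxy)‑2‑hydroxy‑4‑methoxybenzaldehyde; 5, 4‑ethynylphenol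
Product: 6, 4‑{4‑hydroxy‑5‑[(2E)‑3‑(4‑hydroxyphenyl)prop‑2‑enoyl]‑2‑methoxyphenoxy}benzaldehyde
Conditions: 5 (2 equiv, added slowly), [Rh(cod)Cl]2 (2.5 mol %), dppf (5 mol %), Na2CO3 (10 mol %), 1,4‑dioxane, 80 °C, Ar
Reagents that add atoms: none (all new atoms come from reactant 5; 100% atom‑economical addition)
Why: Proposed new method: the reaction class is known, but its use with a terminal arylacetylene carrying a free phenol and with full linear selectivity is an extension; the Rh(I) phenoxide of the salicyl unit inserts into the adjacent aldehyde C–H, the hydride adds to the internal alkyne carbon (Rh goes to the less hindered terminus) and C–C reductive elimination gives the linear enone, the syn addition of acyl and H fixing E, while the non‑chelating 4‑aryloxybenzaldehyde cannot be activated; closest known reaction type is Rh/bisphosphine chelation‑assisted intermolecular alkyne hydroacylation with salicylaldehydes (giving (E)‑2‑hydroxyaryl vinyl ketones) and with 2‑aminobenzaldehydes plus arylacetylenes (linear E‑enones).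

**Step 4**
Reactants: 6 (aldehyde); 7, dimethyl (1‑diazo‑2‑oxopropyl)phosphonate
Product: 8, (2E)‑1‑[5‑(4‑ethynylphenoxy)‑2‑hydroxy‑4‑methoxyphenyl]‑3‑(4‑hydroxyphenyl)prop‑2‑en‑1‑one
Conditions: 7 (1.3 equiv), K2CO3 (4 equiv), MeOH, 0 °C → rt; then dilute AcOH
Reagents that add atoms: dimethyl (1‑diazo‑2‑oxopropyl)phosphonate, COP(=O)(OC)C(=[N+]=[N-])C(C)=O (supplies the one new alkyne carbon; the aldehyde oxygen, N2, phosphate and acetyl are lost)
Why: Ohira–Bestmann (Seyferth–Gilbert) homologation of ArCHO to ArC≡CH; in K2CO3/MeOH the chalcone is a bis‑phenolate (4‑O⁻ and 2′‑O⁻ push into the enone), which switches off dipolar cycloaddition, Michael addition and flavanone closure, and the aryl ketone is inert, so the non‑phenolic aldehyde is the only electrophile and the E‑alkene is untouched.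

**Step 5**
Reactants: 8 (alkyne); 9, 2,4‑dihydroxybenzaldehyde
Product: 10, rhuschalcone III, (2E)‑1‑(2,4‑dihydroxyphenyl)‑3‑[4‑{4‑hydroxy‑5‑[(2E)‑3‑(4‑hydroxyphenyl)prop‑2‑enoyl]‑2‑methoxyphenoxy}phenyl]prop‑2‑en‑1‑one
Conditions: 9 (2.5 equiv), [Rh(cod)Cl]2 (5 mol %), dppf (10 mol %), Na2CO3 (20 mol %), 1,4‑dioxane, 80 °C, Ar; dilute AcOH work‑up
Reagents that add atoms: none (all new atoms come from reactant 9)
Why: Proposed new method: same extension as step 3, now on a polyphenolic substrate; 9 is the only aldehyde with an ortho‑OH and 8 contains the only alkyne, so the Rh‑phenoxide/acyl‑hydride adds H to the internal and acyl to the terminal alkyne carbon in a syn fashion to give the second E‑enone directly, and the existing enone, phenols, OMe and diaryl ether are spectators under these near‑neutral conditions; closest known reaction type is Rh‑catalysed chelation‑assisted alkyne hydroacylation with salicylaldehydes.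

## Compound list

1 | 2‑hydroxy‑4‑methoxybenzaldehyde | COc1ccc(C=O)c(O)c1 | starting material
2 | 2,5‑dihydroxy‑4‑methoxybenzaldehyde | COc1cc(O)c(C=O)cc1O | intermediate
3 | 4‑fluorobenzaldehyde | O=Cc1ccc(F)cc1 | starting material
4 | 5‑(4‑formylphenoxy)‑2‑hydroxy‑4‑methoxybenzaldehyde | COc1cc(O)c(C=O)cc1Oc1ccc(C=O)cc1 | intermediate
5 | 4‑ethynylphenol | C#Cc1ccc(O)cc1 | starting material
6 | 4‑{4‑hydroxy‑5‑[(2E)‑3‑(4‑hydroxyphenyl)prop‑2‑enoyl]‑2‑methoxyphenoxy}benzaldehyde | COc1cc(O)c(C(=O)/C=C/c2ccc(O)cc2)cc1Oc1ccc(C=O)cc1 | intermediate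
7 | dimethyl (1‑diazo‑2‑oxopropyl)phosphonate (Ohira–Bestmann reagent) | COP(=O)(OC)C(=[N+]=[N-])C(C)=O | starting material (reagent)
8 | (2E)‑1‑[5‑(4‑ethynylphenoxy)‑2‑hydroxy‑4‑methoxyphenyl]‑3‑(4‑hydroxyphenyl)prop‑2‑en‑1‑one | COc1cc(O)c(C(=O)/C=C/c2ccc(O)cc2)cc1Oc1ccc(C#C)cc1 | intermediate
9 | 2,4‑dihydroxybenzaldehyde | O=Cc1ccc(O)cc1O | starting material
10 | rhuschalcone III | COc1cc(O)c(C(=O)/C=C/c2ccc(O)cc2)cc1Oc1ccc(/C=C/C(=O)c2ccc(O)cc2O)cc1 | target

## Summary

Total step count: 5. Longest linear sequence: 5 (fully linear, no protecting groups).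

Steps most likely to fail, each with a fallback that changes the approach:

1. **Step 5 (final hydroacylation).** Risks are the branched regioisomer (which would close to an isoflavanone), catalyst sequestration by the chelating product, and alkyne oligomerisation. Fallback: give up C–H acylation for this enone and skip step 4; condense aldehyde 6 with 2,4‑bis(methoxymethoxy)acetophenone (KOH, EtOH, Claisen–Schmidt), then remove MOM with HCl/MeOH.
2. **Step 3 (first hydroacylation).** Risks are the same regiochemistry question and Rh‑mediated polymerisation of 4‑ethynylphenol. Fallback: reach 8 through the ketone series: paeonol → Elbs oxidation → SNAr with 3 → Ohira–Bestmann on the aldehyde (the aryl ketone is inert) → Claisen–Schmidt with 4‑hydroxybenzaldehyde. The bold step is then kept only for step 5.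
3. **Step 4 (Ohira–Bestmann beside an enone).** Risks are pyrazoline formation by diazo cycloaddition and partial flavanone closure. Fallback: carry the alkyne in preformed and masked. Make the ether by Cu‑catalysed Ullmann coupling of 2 with (4‑iodophenylethynyl)triisopropylsilane, then hydroacylate with 5, remove TIPS with TBAF, and hydroacylate with 9.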